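**Plan**

1. Retrosynthesis (lactone atoms O1, C2=O, C3, C4, C5; C7' is the exocyclic carbinol carbon): the phenols are unmasked last; the benzylic CH2 on C3 is traced back to a dithioketal carbon and the C7'–O bond to a C7'–B bond. The lactone is opened at its acyl bond O1–C2 with C5 returned to a methyl ester. The C3–C4 and C7'–B bonds are then cut together, leaving a ferulate ester, B2pin2 and an arylpyruvate-type tert-butyl ketoester.
2. Forward: vanillin is converted into the ketoester by dithiane acylation and methyl ferulate is silylated. One copper-catalysed three-component step joins the acyclic C7'–C4–C3 chain. Ester reduction and acid lactonisation close the only ring, then C–B oxidation, desulfurisation and desilylation finish the molecule.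
3. Stereochemistry: C7' is set by the chiral bisphosphine on copper in the borylcupration. C4 and C3 follow in the same step by substrate control (enolate attack anti to C–B, closed chair aldol). C–B to C–O oxidation is stereoretentive and no later step touches the three centres.
4. Enabling feature: C7', C4 and C3 are contiguous; C4 is α to ring carbon C5 (a carboxyl carbon at the outset) and C3 is the ketone carbon of an α-ketoester whose ester carbon becomes C2. The triad is therefore an enoate β-carbon/α-carbon pair added to a pyruvate carbonyl.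
5. Design choices: arylpyruvic esters exist largely as enols whose O–H would quench a copper enolate, so the ketoester carries a 1,3-dithiane at the benzylic carbon (no α-hydrogen, reduced to CH2 later). The phenols are TIPS ethers for stability to alkoxide, borohydride and perborate.

Key step: step 5

Abbreviations: Ar = 3-methoxy-4-(triisopropylsilyloxy)phenyl; Bpin = 4,4,5,5-tetramethyl-1,3,2-dioxaborolan-2-yl.

Assumption: the sense of induction of the Josiphos-type ligand is not taken for granted; wherever the ligand is named, the antipode that delivers boron to the face giving the (R)-boronate is meant.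

**Step 1**
Reactants: 1 vanillin
Product: 2 2-(4-hydroxy-3-methoxyphenyl)-1,3-dithiane
Conditions: HS(CH2)3SH, BF3·OEt2 (cat.), CH2Cl2, 0 °C → rt
Reagents that add atoms: propane-1,3-dithiol, SCCCS
Why: Lewis-acid-catalysed dithioacetalisation of an aromatic aldehyde (first stage of Corey–Seebach umpolung) is routine and tolerates the free phenol.

**Step 2**
Reactants: 2 2-(4-hydroxy-3-methoxyphenyl)-1,3-dithiane
Product: 3 2-Ar-1,3-dithiane
Conditions: TIPSCl, imidazole, DMF, rt
Reagents that add atoms: chlorotriisopropylsilane, CC(C)[Si](Cl)(C(C)C)C(C)C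
Why: imidazole-promoted silylation of a phenol gives an aryl TIPS ether that withstands butyllithium, alkoxide, hydride, TFA and perborate in the later steps.

**Step 3**
Reactants: 3 2-Ar-1,3-dithiane; 4 di-tert-butyl oxalate
Product: 6 tert-butyl 2-oxo-2-(2-Ar-1,3-dithian-2-yl)acetate, via lithiated dithiane 5 (not isolated)
Conditions: n-BuLi, THF, −78 → −20 °C; then added to 4 (3 equiv), THF, −78 °C; aq. NH4Cl
Reagents that add atoms: none
Why: Corey–Seebach acylation of a 2-aryl-2-lithio-1,3-dithiane with an oxalate diester, where inverse addition to excess oxalate stops at mono-acylation, gives a ketoester with no α-hydrogen.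

**Step 4**
Reactants: 7 methyl (E)-ferulate
Product: 8 methyl (E)-3-Ar-prop-2-enoate
Conditions: TIPSCl, imidazole, DMF, rt
Reagents that add atoms: chlorotriisopropylsilane, CC(C)[Si](Cl)(C(C)C)C(C)C
Why: imidazole-promoted phenol silylation leaves the enoate untouched and removes the only acidic proton of the Michael acceptor.

**Step 5**
Reactants: 8 methyl (E)-3-Ar-prop-2-enoate; 9 bis(pinacolato)diboron; 6 tert-butyl 2-oxo-2-(2-Ar-1,3-dithian-2-yl)acetate
Product: 12 1-tert-butyl 4-methyl (2S,3R)-2-hydroxy-2-(2-Ar-1,3-dithian-2-yl)-3-[(R)-Ar(Bpin)methyl]butanedioate, via β-boryl copper enolate 10 (not isolated), via O-boryl aldolate 11 (not isolated)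
Conditions: CuCl (5 mol %), NaOtBu (6 mol %), Josiphos-type bisphosphine (6 mol %), 9 (1.3 equiv), 6 (1.2 equiv), THF, no protic additive, 0 °C → rt; aq. NH4Cl
Reagents that add atoms: none
Why: Proposed new method: a ligated Cu–Bpin (from CuOtBu and 9) adds to the β-carbon of 8 to give copper enolate 10, which, with no proton source present, adds to the ketone of 6; the tertiary copper alkoxide is then borylated by 9 to give 11 and return Cu–Bpin, and aqueous work-up cleaves the O–B bond. The closest known reaction types are the copper-catalysed enantioselective β-borylation of cinnamates and copper-catalysed domino conjugate borylation–aldol reactions with aldehydes or simple ketones, but an α-ketoester acceptor combined with a β-aryl enoate has not been shown. No ring is closed. The boron-bearing carbon is set (R) by the chiral bisphosphine in the borylcupration; the neighbouring carbon by reaction of the enolate anti to the C–B bond in the conformer whose benzylic hydrogen eclipses the enolate (allylic strain); the carbinol carbon by a closed six-membered Zimmerman–Traxler chair of the (Z)-enolate in which the bulky dithianyl-aryl group of the ketone is equatorial and the ester is axial beside copper. The step needs Cu–B to add to the enoate rather than the ketone and C–C bond formation to outrun protonation or O-borylation of the enolate: the dithioketal carbon leaves 6 without acidic hydrogens and shields its ketone from borylcupration, while the adjacent ester keeps that ketone electrophilic.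

**Step 6**
Reactants: 12 β-boryl aldol adduct (diester)
Product: 13 tert-butyl (2S,3S,4R)-2-hydroxy-3-(hydroxymethyl)-4-Ar-2-(2-Ar-1,3-dithian-2-yl)-4-(Bpin)butanoate
Conditions: LiBH4, THF, 0 °C → rt; aq. NH4Cl
Reagents that add atoms: none
Why: chemoselective lithium borohydride ester reduction takes the methyl ester and leaves the tert-butyl ester on the fully substituted carbon, as is standard for mixed methyl/tert-butyl diesters, and no stereocentre is involved.

**Step 7**
Reactants: 13 diol tert-butyl ester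
Product: 15 (3S,4S)-3-hydroxy-3-(2-Ar-1,3-dithian-2-yl)-4-[(R)-Ar(Bpin)methyl]dihydrofuran-2(3H)-one, via hydroxy acid 14 (not isolated)
Conditions: TFA/CH2Cl2 (1:4), 0 °C → rt
Reagents that add atoms: none
Why: acid-mediated tert-butyl ester cleavage followed by γ-lactonisation (5-exo-trig acyl substitution) can only use the primary hydroxyl, because the benzylic oxygen is still masked as C–B, which also keeps the electron-rich benzylic position from ionising in acid.

**Step 8**
Reactants: 15 boryl lactone
Product: 16 (3S,4R)-3-hydroxy-4-[(R)-Ar(hydroxy)methyl]-3-(2-Ar-1,3-dithian-2-yl)dihydrofuran-2(3H)-one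
Conditions: NaBO3·4H2O, THF/H2O (1:1), 0 °C → rt
Reagents that add atoms: sodium perborate, [Na+].[O-]B1OO1
Why: perborate oxidation of a secondary alkylboronic ester proceeds by 1,2-migration from boron to oxygen with retention, so the (R)-carbinol follows from the (R)-boronate, and it should be much faster than sulfide oxidation or lactone hydrolysis under these mild conditions.

**Step 9**
Reactants: 16 dithianyl hydroxy lactone
Product: 17 (3S,4R)-3-hydroxy-3-(Ar-methyl)-4-[(R)-Ar(hydroxy)methyl]dihydrofuran-2(3H)-one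
Conditions: Raney Ni (W-2, washed neutral), EtOH, rt
Reagents that add atoms: none
Why: Mozingo-type Raney nickel desulfurisation turns the dithioketal carbon into the benzylic CH2 without touching a stereocentre, and is expected to spare the lactone, silyl ethers and secondary benzylic alcohol as it does in related dithiane-derived lignan lactone carbinols.

**Step 10**
Reactants: 17 bis-TIPS lactone
Product: 18 (3S,4R)-3-hydroxy-3-(4-hydroxy-3-methoxybenzyl)-4-[(R)-hydroxy(4-hydroxy-3-methoxyphenyl)methyl]dihydrofuran-2(3H)-one (target)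
Conditions: TBAF, AcOH (1:1), THF, 0 °C
Reagents that add atoms: none
Why: fluoride cleavage of aryl silyl ethers is fast, and buffering with acetic acid keeps phenoxide low so that translactonisation and quinone methide formation at the benzylic carbinol are avoided.

**Compound list**

1 | vanillin (4-hydroxy-3-methoxybenzaldehyde) | COc1cc(C=O)ccc1O | starting material
2 | 2-(4-hydroxy-3-methoxyphenyl)-1,3-dithiane | COc1cc(C2SCCCS2)ccc1O | intermediate
3 | 2-[3-methoxy-4-(triisopropylsilyloxy)phenyl]-1,3-dithiane | COc1cc(C2SCCCS2)ccc1O[Si](C(C)C)(C(C)C)C(C)C | intermediate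
4 | di-tert-butyl oxalate | CC(C)(C)OC(=O)C(=O)OC(C)(C)C | starting material
5 | 2-lithio-2-Ar-1,3-dithiane; not isolated | COc1cc(C2([Li])SCCCS2)ccc1O[Si](C(C)C)(C(C)C)C(C)C | intermediate
6 | tert-butyl 2-oxo-2-(2-Ar-1,3-dithian-2-yl)acetate | COc1cc(C2(SCCCS2)C(=O)C(=O)OC(C)(C)C)ccc1O[Si](C(C)C)(C(C)C)C(C)C | intermediate
7 | methyl (E)-ferulate, methyl (E)-3-(4-hydroxy-3-methoxyphenyl)prop-2-enoate | COC(=O)/C=C/c1ccc(O)c(OC)c1 | starting material
8 | methyl (E)-3-[3-methoxy-4-(triisopropylsilyloxy)phenyl]prop-2-enoate | COC(=O)/C=C/c1ccc(O[Si](C(C)C)(C(C)C)C(C)C)c(OC)c1 | intermediate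
9 | bis(pinacolato)diboron | CC1(C)OB(OC1(C)C)B1OC(C)(C)C(C)(C)O1 | starting material
10 | copper(I) (Z)-enolate of methyl (R)-3-Ar-3-(Bpin)propanoate (bisphosphine on copper not drawn); not isolated | [Cu]O/C(OC)=C\[C@@H](B1OC(C)(C)C(C)(C)O1)c1ccc(O[Si](C(C)C)(C(C)C)C(C)C)c(OC)c1 | intermediate
11 | 1-tert-butyl 4-methyl (2S,3R)-2-(Bpin-oxy)-2-(2-Ar-1,3-dithian-2-yl)-3-[(R)-Ar(Bpin)methyl]butanedioate; not isolated | COc1cc(C3(SCCCS3)[C@@](OB4OC(C)(C)C(C)(C)O4)(C(=O)OC(C)(C)C)[C@H](C(=O)OC)[C@@H](B2OC(C)(C)C(C)(C)O2)c2ccc(O[Si](C(C)C)(C(C)C)C(C)C)c(OC)c2)ccc1O[Si](C(C)C)(C(C)C)C(C)C | intermediate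
12 | 1-tert-butyl 4-methyl (2S,3R)-2-hydroxy-2-(2-Ar-1,3-dithian-2-yl)-3-[(R)-Ar(Bpin)methyl]butanedioate | COc1cc(C3(SCCCS3)[C@@](O)(C(=O)OC(C)(C)C)[C@H](C(=O)OC)[C@@H](B2OC(C)(C)C(C)(C)O2)c2ccc(O[Si](C(C)C)(C(C)C)C(C)C)c(OC)c2)ccc1O[Si](C(C)C)(C(C)C)C(C)C | intermediate
13 | tert-butyl (2S,3S,4R)-2-hydroxy-3-(hydroxymethyl)-4-Ar-2-(2-Ar-1,3-dithian-2-yl)-4-(Bpin)butanoate | COc1cc(C3(SCCCS3)[C@@](O)(C(=O)OC(C)(C)C)[C@H](CO)[C@@H](B2OC(C)(C)C(C)(C)O2)c2ccc(O[Si](C(C)C)(C(C)C)C(C)C)c(OC)c2)ccc1O[Si](C(C)C)(C(C)C)C(C)C | intermediate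
14 | (2S,3S,4R)-2-hydroxy-3-(hydroxymethyl)-4-Ar-2-(2-Ar-1,3-dithian-2-yl)-4-(Bpin)butanoic acid; not isolated | COc1cc(C3(SCCCS3)[C@@](O)(C(=O)O)[C@H](CO)[C@@H](B2OC(C)(C)C(C)(C)O2)c2ccc(O[Si](C(C)C)(C(C)C)C(C)C)c(OC)c2)ccc1O[Si](C(C)C)(C(C)C)C(C)C | intermediate
15 | (3S,4S)-3-hydroxy-3-(2-Ar-1,3-dithian-2-yl)-4-[(R)-Ar(Bpin)methyl]dihydrofuran-2(3H)-one | COc1cc(C3(SCCCS3)[C@@]4(O)C(=O)OC[C@@H]4[C@@H](B2OC(C)(C)C(C)(C)O2)c2ccc(O[Si](C(C)C)(C(C)C)C(C)C)c(OC)c2)ccc1O[Si](C(C)C)(C(C)C)C(C)C | intermediate
16 | (3S,4R)-3-hydroxy-4-[(R)-Ar(hydroxy)methyl]-3-(2-Ar-1,3-dithian-2-yl)dihydrofuran-2(3H)-one | COc1cc(C3(SCCCS3)[C@@]4(O)C(=O)OC[C@@H]4[C@@H](O)c2ccc(O[Si](C(C)C)(C(C)C)C(C)C)c(OC)c2)ccc1O[Si](C(C)C)(C(C)C)C(C)C | intermediate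
17 | (3S,4R)-3-hydroxy-3-[3-methoxy-4-(triisopropylsilyloxy)benzyl]-4-{(R)-hydroxy[3-methoxy-4-(triisopropylsilyloxy)phenyl]methyl}dihydrofuran-2(3H)-one | COc1cc(C[C@@]2(O)C(=O)OC[C@@H]2[C@@H](O)c2ccc(O[Si](C(C)C)(C(C)C)C(C)C)c(OC)c2)ccc1O[Si](C(C)C)(C(C)C)C(C)C | intermediate
18 | (3S,4R)-3-hydroxy-3-(4-hydroxy-3-methoxybenzyl)-4-[(R)-hydroxy(4-hydroxy-3-methoxyphenyl)methyl]dihydrofuran-2(3H)-one | COc1cc(C[C@@]2(O)C(=O)OC[C@@H]2[C@@H](O)c2ccc(O)c(OC)c2)ccc1O | target

**Step count and risks**

Total steps: 10. Longest linear sequence: 9 (vanillin, steps 1–3 and 5–10).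

Steps most likely to fail:

1. Step 5 (proposed new method). The copper enolate may be protonated or O-borylated faster than it adds to the crowded ketone. Cu–B may add to the ketoester instead of the enoate. The aldolate may revert before it is trapped, or facial selectivity at the ketone may be poor. The fallback forms the two bonds in separate, known operations. Setting out from 8, the established copper-catalysed enantioselective conjugate borylation with methanol as proton source (CuCl, NaOtBu, the same ligand antipode, 9, MeOH, THF) would give methyl (R)-3-Ar-3-(Bpin)propanoate F1. Perborate oxidation would then give methyl (R)-3-Ar-3-hydroxypropanoate F2. Its dilithium dianion (LDA, 2.2 equiv, THF, −78 → −40 °C, Fráter–Seebach conditions) would be added to ketoester 6. The chelated enolate reacts anti to the carbinol substituent, which is the relationship needed between C7' and C4. This should give 1-tert-butyl 4-methyl (2S,3R)-2-hydroxy-3-[(R)-Ar(hydroxy)methyl]-2-(2-Ar-1,3-dithian-2-yl)butanedioate F3, any C3 epimer being removed by chromatography. LiBH4 would reduce the methyl ester to tert-butyl (2S,3R,4R)-2,4-dihydroxy-3-(hydroxymethyl)-4-Ar-2-(2-Ar-1,3-dithian-2-yl)butanoate F4. Base-catalysed lactonisation through the primary alkoxide (cat. KOtBu, THF, 0 °C; acid is avoided because the benzylic alcohol is now free) comes back to the route at 16.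

2. Step 9. The nickel surface may hydrogenolyse the electron-rich benzylic C–O bond, or C–S cleavage at the crowded carbon may stall. The fallback changes the order so that sulfur leaves while the benzylic position still carries boron. Setting out from 15, Raney nickel (EtOH, rt) would give (3S,4S)-3-hydroxy-3-(Ar-methyl)-4-[(R)-Ar(Bpin)methyl]dihydrofuran-2(3H)-one F5. Perborate oxidation of F5 comes back to the route at 17. This order also removes any competition between boronate and sulfide oxidation.

3. Step 6. Hydride delivery to the crowded methyl ester may be slow. That would leave time for base-induced retro-aldol cleavage of the β-hydroxy ester, attack on the α-hydroxy tert-butyl ester, or lactonisation in the flask followed by over-reduction. The fallback separates ester cleavage from reduction. Setting out from 12, trimethyltin hydroxide (1,2-dichloroethane, 70 °C) would cleave only the methyl ester to (2R,3S)-4-tert-butoxy-3-hydroxy-2-[(R)-Ar(Bpin)methyl]-3-(2-Ar-1,3-dithian-2-yl)-4-oxobutanoic acid F6. BH3·SMe2 (THF, 0 °C), which reduces carboxylic acids but not tert-butyl esters, then comes back to the route at 13.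

**Further compounds**

F1 | step 5 | methyl (R)-3-[3-methoxy-4-(triisopropylsilyloxy)phenyl]-3-(4,4,5,5-tetramethyl-1,3,2-dioxaborolan-2-yl)propanoate | COC(=O)C[C@@H](B1OC(C)(C)C(C)(C)O1)c1ccc(O[Si](C(C)C)(C(C)C)C(C)C)c(OC)c1
F2 | step 5 | methyl (R)-3-hydroxy-3-[3-methoxy-4-(triisopropylsilyloxy)phenyl]propanoate | COC(=O)C[C@@H](O)c1ccc(O[Si](C(C)C)(C(C)C)C(C)C)c(OC)c1
F3 | step 5 | 1-tert-butyl 4-methyl (2S,3R)-2-hydroxy-3-[(R)-Ar(hydroxy)methyl]-2-(2-Ar-1,3-dithian-2-yl)butanedioate | COc1cc(C3(SCCCS3)[C@@](O)(C(=O)OC(C)(C)C)[C@H](C(=O)OC)[C@@H](O)c2ccc(O[Si](C(C)C)(C(C)C)C(C)C)c(OC)c2)ccc1O[Si](C(C)C)(C(C)C)C(C)C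
F4 | step 5 | tert-butyl (2S,3R,4R)-2,4-dihydroxy-3-(hydroxymethyl)-4-Ar-2-(2-Ar-1,3-dithian-2-yl)butanoate | COc1cc(C3(SCCCS3)[C@@](O)(C(=O)OC(C)(C)C)[C@H](CO)[C@@H](O)c2ccc(O[Si](C(C)C)(C(C)C)C(C)C)c(OC)c2)ccc1O[Si](C(C)C)(C(C)C)C(C)C
F5 | step 9 | (3S,4S)-3-hydroxy-3-[3-methoxy-4-(triisopropylsilyloxy)benzyl]-4-[(R)-Ar(Bpin)methyl]dihydrofuran-2(3H)-one | COc1cc(C[C@@]2(O)C(=O)OC[C@@H]2[C@@H](B3OC(C)(C)C(C)(C)O3)c2ccc(O[Si](C(C)C)(C(C)C)C(C)C)c(OC)c2)ccc1O[Si](C(C)C)(C(C)C)C(C)C
F6 | step 6 | (2R,3S)-4-tert-butoxy-3-hydroxy-2-[(R)-Ar(Bpin)methyl]-3-(2-Ar-1,3-dithian-2-yl)-4-oxobutanoic acid | COc1cc(C3(SCCCS3)[C@@](O)(C(=O)OC(C)(C)C)[C@H](C(=O)O)[C@@H](B2OC(C)(C)C(C)(C)O2)c2ccc(O[Si](C(C)C)(C(C)C)C(C)C)c(OC)c2)ccc1O[Si](C(C)C)(C(C)C)C(C)C
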